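A small charge of solid reagent showed me the limit. In the dawn run, with 0.045 M of it on 0.10 M of starting material, 43.3 % of the starting material had gone by 5.00 h, close to the charge ratio of 45.0 %, and the loss was slowing.

| flask | starting material | solid reagent | remark | time |
|---|---|---|---|---|
| dawn | 0.10 M | 0.045 M | run made earlier |  |
| midnight | 0.10 M | 0.068 M | run made earlier |  |
| summer | 0.20 M | 0.090 M | run made earlier |  |
| red | 0.10 M | 0.0900 M |  | 15 h |
| violet | 0.10 M | 0.0900 M |  | 8.0 h |

| run | time / h | starting material / % | target / % | loose pair / % | tight pair / % | isomer of the product / % |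
|---|---|---|---|---|---|---|
| dawn | 0.417 | 93.5 | 2.4 | 0.8 | 1.3 | 2.5 |
| dawn | 0.667 | 90.8 | 5.5 | 0 | 0.4 | 2.3 |
| dawn | 1.00 | 86.1 | 9.1 | 1.4 | 0.6 | 3.6 |
| dawn | 2.00 | 73.5 | 16.7 | 0 | 0 | 9.3 |
| dawn | 3.00 | 63.8 | 21.8 | 0 | 0 | 12.8 |
| dawn | 5.00 | 56.7 | 29.7 | 0 | 0.3 | 14.2 |
| midnight | 0.833 | 89.1 | 5.0 | 0.4 | 0.9 | 2.1 |
| midnight | 1.50 | 78.9 | 12.5 | 0.5 | 0 | 7.9 |
| midnight | 2.50 | 69.8 | 20.5 | 0 | 2.0 | 10.0 |
| midnight | 3.00 | 64.4 | 24.0 | 0 | 1.3 | 11.1 |
| midnight | 4.00 | 53.9 | 29.9 | 1.4 | 0 | 14.5 |
| midnight | 5.00 | 45.1 | 36.9 | 0.7 | 0.5 | 18.8 |
| summer | 0.417 | 94.7 | 3.0 | 0.9 | 0.4 | 1.3 |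
| summer | 0.667 | 92.0 | 3.8 | 0 | 0 | 1.7 |
| summer | 1.33 | 84.5 | 10.7 | 1.2 | 0 | 5.0 |
| summer | 2.50 | 72.7 | 18.7 | 0 | 0 | 9.0 |
| summer | 5.00 | 54.9 | 30.9 | 0 | 0 | 15.3 |

(readings scatter by 1 percentage point)

- solid, in amounts per volume of the solution: solid reagent
- at the start none of the solid reagent is in solution

* which of these there is most of at the end, counted by the starting material in it, red (loose pair / isomer of the product / starting material / target / tight pair)
* which of these there is most of at the end, counted by the starting material in it, violet (loose pair / isomer of the product / starting material / target / tight pair)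
* final amount of the leader among these, as a percentage of the starting material charged, in red
* final amount of the leader among these, as a percentage of the starting material charged, in violet

So I took the solid reagent as the limiting reagent, used one for one. The last summer reading put the target's share of the two products at 66.9 %. That share times the solid reagent charged over the starting material charged is the target's ceiling, which for red was 60.2 %.

For the rest I replaced each curve by a mean first-order rate. The first 2.50 h of summer gave 0.128 h⁻¹, and the whole midnight run gave 0.159 h⁻¹, which is faster. Then: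

target = share × (1 − exp(−rate × time))

red: from 57.1 % up to the ceiling, since the faster rate gives 60.7 %, above it

violet: from 42.8 % to 48.2 %

These ranges are estimates from mean rates and not strict bounds, since a mean rate leaves out the slowing seen in dawn.

The forecast named target in both flasks, with 59 % in red and 46 % in violet, both inside my brackets. It held that “the amount of solid doesn't affect the rate while some remains”.

Red gave 57.2 % of target and violet 48.0 %, with target leading in both. Left to 150 h, red stands at 59.7 %, level with the ceiling of 60.2 %. At 15 h red was 3 percentage points short of it, with 0 % solid reagent left as solid and 0.00403 M of partner, its dissolved form, in solution.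

    partner + loose pair → isomer of the product (k = 34.0 M⁻¹ min⁻¹)
    partner + tight pair → target (k = 65.0 M⁻¹ min⁻¹)
    solid reagent ⇌ partner, rate k3*(cs3 - [partner]) while solid is left; crystals form when [partner] > cs3 (solubility = 16.0 mM, k = 0.120 min⁻¹)
    starting material ⇌ tight pair (K = 0.00200, k = 0.0440 min⁻¹)
    tight pair ⇌ loose pair (K = 1.30, k = 1.70 min⁻¹)

A neighbour of red charged with 0.25 M of starting material has a ceiling of 24.1 %. That flask gives 23.5 % of target at 15.0 h, just under that ceiling, with 0 % solid reagent left and starting material leading, not target.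

The runs were computed for substances that don't exist; the scatter is artificial.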